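**Retrosynthetic overview**
- Feature: the only stereocentre, C8 (S), carries the ring A aryloxy oxygen. It is flanked by C7, the benzylic carbon of ring B, and the C4 oxygen of ring B stands para to C7.
- The C7 methylene is traced back to a C7 acetate. Hydride captures the ring B para-quinone methide at C7 and leaves C8 untouched. The acetate comes from the C7 carbinol and that from the C7 ketone.
- With C7 as a ketone, C8–H becomes exchangeable. The racemic 7-oxo ether is therefore channelled into one C8 configuration by an enzymatic dynamic reductive kinetic resolution.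
- The hindered C8–O(ring A) bond is disconnected at the racemic stage: 4-allyl-2,6-dimethoxyphenoxide plus the α-bromoketone made from O-TIPS propiovanillone.
- No ring is formed at any point; rings A and B are both bought intact.

Key step: step 4

Assumption: neolignan numbering is used (C7 benzylic, C8 the oxygenated methine, ring A the allyl-dimethoxyphenyl ring, ring B the guaiacyl ring), and a ketoreductase variant with the required C8 discrimination is taken to be reachable by panel screening and directed evolution.

**Step 1**
Reactants: 1 1-(4-hydroxy-3-methoxyphenyl)propan-1-one (propiovanillone)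
Product: 2 1-[3-methoxy-4-(triisopropylsilyloxy)phenyl]propan-1-one
Conditions: TIPSCl (1.2 equiv), imidazole (2.5 equiv), DMF, rt
Reagents that add atoms: triisopropylsilyl chloride, CC(C)[Si](Cl)(C(C)C)C(C)C
Why: Imidazole-promoted O-silylation of a phenol; TIPS is the common silyl group most resistant to base, it keeps ring B from ionising in steps 3 and 4, and it later serves as the fluoride trigger of step 6.

**Step 2**
Reactants: 2 1-[3-methoxy-4-(triisopropylsilyloxy)phenyl]propan-1-one
Product: 3 rac-2-bromo-1-[3-methoxy-4-(triisopropylsilyloxy)phenyl]propan-1-one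
Conditions: CuBr2 (2.1 equiv), EtOAc, reflux
Reagents that add atoms: CuBr2, [Cu+2].[Br-].[Br-]
Why: Heterogeneous α-bromination of an aryl ketone by CuBr2 (divalent copper ends as CuBr) runs through the enol and should stop at the monobromide; the acyl group and the bulky silyl ether shield ring B from nuclear bromination, no alkene is present yet, and the new C8 centre is deliberately racemic.

**Step 3**
Reactants: 3 rac-2-bromo-1-[3-methoxy-4-(triisopropylsilyloxy)phenyl]propan-1-one; 4 4-allyl-2,6-dimethoxyphenol (0.95 equiv)
Product: 5 rac-2-(4-allyl-2,6-dimethoxyphenoxy)-1-[3-methoxy-4-(triisopropylsilyloxy)phenyl]propan-1-one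
Conditions: K2CO3 (1.5 equiv), dry acetone, 45 °C
Reagents that add atoms: none
Why: Williamson-type SN2 displacement at a carbonyl-activated secondary bromide is the standard way to build 8-O-4' ethers even from 2,6-disubstituted phenoxides; keeping phenol 4 limiting in dry acetone leaves little free phenoxide to attack silicon, and C8 stays racemic, which is what step 4 requires.

**Step 4**
Reactants: 5 rac-2-(4-allyl-2,6-dimethoxyphenoxy)-1-[3-methoxy-4-(triisopropylsilyloxy)phenyl]propan-1-one
Product: 7 (1S,2S)-2-(4-allyl-2,6-dimethoxyphenoxy)-1-[3-methoxy-4-(triisopropylsilyloxy)phenyl]propan-1-ol, via achiral enolate 6 (not isolated)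
Conditions: evolved NADPH-dependent ketoreductase (short-chain dehydrogenase/reductase class), NADP+ (cat.), i-PrOH/0.1 M NaHCO3–Na2CO3 buffer pH 9.5 (3:7), 40 °C, N2 sweep to strip acetone
Reagents that add atoms: none
Why: Proposed new method: the carbonate buffer reversibly removes C8–H of 5, which is acidified by the C7 aryl ketone and by the inductively withdrawing ring A aryloxy group, so the ketone enantiomers interconvert through planar enolate 6 while the enzyme seats only the (8S)-ketone productively and passes the C4 hydride of NADPH to the Re face of C7=O, the same enzyme recharging the cofactor from i-PrOH. The closest known reaction type is ketoreductase dynamic reductive kinetic resolution of racemic α-substituted β-keto esters, α-amido aryl ketones and 2-substituted cyclic ketones; an acyclic α-aryloxy propiophenone flanked by two bulky groups has not been shown and calls for screening and evolution of a scaffold that accepts bulky-bulky ketones. No ring closes and no skeletal bond forms; only the C7–H bond is made. C8 (S) is set by the enzyme's choice between the substrate enantiomers (separate pockets for methyl and aryloxy) and is locked once C7 is sp3 because the alcohol cannot enolise, whereas C7 (S) is set by facial hydride delivery and does not matter because step 6 erases it. The selectivity needed is a high enantiomer preference at C8 together with racemisation faster than reduction of the slow enantiomer; the substrate secures this through the acidity of C8–H and through the TIPS ether, which stops ring B from becoming a phenoxide that would deaden both the carbonyl and C8–H. The allyl group, the aryl ethers and the hindered silyl ether should be inert at this pH, the α-aryloxy enolate has no β-leaving group to lose, and stripping acetone pulls the redox equilibrium forward.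

**Step 5**
Reactants: 7 (1S,2S)-2-(4-allyl-2,6-dimethoxyphenoxy)-1-[3-methoxy-4-(triisopropylsilyloxy)phenyl]propan-1-ol
Product: 8 (1S,2S)-2-(4-allyl-2,6-dimethoxyphenoxy)-1-[3-methoxy-4-(triisopropylsilyloxy)phenyl]propyl acetate
Conditions: Ac2O (2 equiv), DMAP (cat.), pyridine/CH2Cl2, 0 °C to rt
Reagents that add atoms: acetic anhydride, CC(=O)OC(C)=O
Why: DMAP-catalysed acylation of a secondary benzylic alcohol touches only the O–H bond, so C7 and C8 keep their configuration, and the C7 oxygen becomes a leaving group that stays dormant until ring B is unmasked.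

**Step 6**
Reactants: 8 (1S,2S)-2-(4-allyl-2,6-dimethoxyphenoxy)-1-[3-methoxy-4-(triisopropylsilyloxy)phenyl]propyl acetate
Product: 11 4-[(2S)-2-(4-allyl-2,6-dimethoxyphenoxy)propyl]-2-methoxyphenol, via phenoxide acetate 9 (not isolated), via para-quinone methide 10 (not isolated)
Conditions: Bu4NBH4 (3 equiv), then Bu4NF (1.0 M in THF, 1.2 equiv, dropwise), THF/i-PrOH (9:1), 0 °C; then cold aq. 1 M HCl
Reagents that add atoms: none
Why: Fluoride cleaves the aryl silyl ether, phenoxide 9 expels acetate by 1,6-elimination, and para-quinone methide 10 is trapped at once by borohydride at C7 with rearomatisation of ring B (the known reductive deoxygenation of para-hydroxybenzyl esters and of lignin-type β-aryl ether quinone methides); no bond to C8 is made or broken so its S configuration persists, C7 becomes CH2, the all-ammonium reagent pair avoids loss of fluoride as NaF, and i-PrOH destroys the borane formed before it can hydroborate the allyl group.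

**Compound list**
1 | 1-(4-hydroxy-3-methoxyphenyl)propan-1-one | CCC(=O)c1ccc(O)c(OC)c1 | starting material
2 | 1-[3-methoxy-4-(triisopropylsilyloxy)phenyl]propan-1-one | CCC(=O)c1ccc(O[Si](C(C)C)(C(C)C)C(C)C)c(OC)c1 | intermediate
3 | rac-2-bromo-1-[3-methoxy-4-(triisopropylsilyloxy)phenyl]propan-1-one | CC(Br)C(=O)c1ccc(O[Si](C(C)C)(C(C)C)C(C)C)c(OC)c1 | intermediate
4 | 4-allyl-2,6-dimethoxyphenol | C=CCc1cc(OC)c(O)c(OC)c1 | starting material
5 | rac-2-(4-allyl-2,6-dimethoxyphenoxy)-1-[3-methoxy-4-(triisopropylsilyloxy)phenyl]propan-1-one | C=CCc1cc(OC)c(OC(C)C(=O)c2ccc(O[Si](C(C)C)(C(C)C)C(C)C)c(OC)c2)c(OC)c1 | intermediate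
6 | C7–C8 enolate of 5 (anion shown, geometry undefined) | C=CCc1cc(OC)c(OC(C)=C([O-])c2ccc(O[Si](C(C)C)(C(C)C)C(C)C)c(OC)c2)c(OC)c1 | intermediate
7 | (1S,2S)-2-(4-allyl-2,6-dimethoxyphenoxy)-1-[3-methoxy-4-(triisopropylsilyloxy)phenyl]propan-1-ol | C=CCc1cc(OC)c(O[C@@H](C)[C@@H](O)c2ccc(O[Si](C(C)C)(C(C)C)C(C)C)c(OC)c2)c(OC)c1 | intermediate
8 | (1S,2S)-2-(4-allyl-2,6-dimethoxyphenoxy)-1-[3-methoxy-4-(triisopropylsilyloxy)phenyl]propyl acetate | C=CCc1cc(OC)c(O[C@@H](C)[C@@H](OC(C)=O)c2ccc(O[Si](C(C)C)(C(C)C)C(C)C)c(OC)c2)c(OC)c1 | intermediate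
9 | 4-[(1S,2S)-1-acetoxy-2-(4-allyl-2,6-dimethoxyphenoxy)propyl]-2-methoxyphenoxide (anion shown) | C=CCc1cc(OC)c(O[C@@H](C)[C@@H](OC(C)=O)c2ccc([O-])c(OC)c2)c(OC)c1 | intermediate
10 | 4-[(2S)-2-(4-allyl-2,6-dimethoxyphenoxy)propylidene]-2-methoxycyclohexa-2,5-dien-1-one (exocyclic alkene geometry undefined) | C=CCc1cc(OC)c(O[C@@H](C)C=C2C=CC(=O)C(OC)=C2)c(OC)c1 | intermediate
11 | 4-[(2S)-2-(4-allyl-2,6-dimethoxyphenoxy)propyl]-2-methoxyphenol | C=CCc1cc(OC)c(O[C@@H](C)Cc2ccc(O)c(OC)c2)c(OC)c1 | target

**Total step count:** 6. **Longest linear sequence:** 6 steps (1 to 11); phenol 4 enters as purchased in step 3.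

**Steps most likely to fail**

1. Step 4.
   - What may go wrong:
     - No variant may accept a ketone with two bulky flanks.
     - The enzyme may control only the carbonyl face and discriminate poorly between the C8 enantiomers.
     - Enolisation of the sparingly soluble ketone may lag behind reduction, so that the process degenerates into a plain kinetic resolution.
   - Fallback (chiral pool in place of resolution, known chemistry only), setting out from 4:
     - A Mitsunobu reaction of 4 with ethyl (R)-lactate (PPh3, DIAD, THF, 0 °C to rt) should give, with inversion, ethyl (2S)-2-(4-allyl-2,6-dimethoxyphenoxy)propanoate F1.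
     - MeNH(OMe)·HCl and i-PrMgCl in THF at −20 °C convert it into (2S)-2-(4-allyl-2,6-dimethoxyphenoxy)-N-methoxy-N-methylpropanamide F2.
     - Separately, commercial 4-bromo-2-methoxyphenol is silylated (TIPSCl, imidazole, DMF) to (4-bromo-2-methoxyphenoxy)triisopropylsilane F3. This is lithiated (n-BuLi, THF, −78 °C) to [3-methoxy-4-(triisopropylsilyloxy)phenyl]lithium F4.
     - Weinreb ketone synthesis from F2 and F4 at −78 °C gives (2S)-2-(4-allyl-2,6-dimethoxyphenoxy)-1-[3-methoxy-4-(triisopropylsilyloxy)phenyl]propan-1-one F5.
     - F5 is reduced without delay (NaBH4, THF/MeOH, −40 °C) before it can enolise.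
     - The route is rejoined at 7, which forms together with its C7 epimer (1R,2S)-2-(4-allyl-2,6-dimethoxyphenoxy)-1-[3-methoxy-4-(triisopropylsilyloxy)phenyl]propan-1-ol F6.
     - The epimer travels through steps 5 and 6 as (1R,2S)-2-(4-allyl-2,6-dimethoxyphenoxy)-1-[3-methoxy-4-(triisopropylsilyloxy)phenyl]propyl acetate F7 and 4-[(1R,2S)-1-acetoxy-2-(4-allyl-2,6-dimethoxyphenoxy)propyl]-2-methoxyphenoxide F8. It merges with the main line in quinone methide 10.

2. Step 6.
   - What may go wrong:
     - The quinone methide may lose C8–H under the basic conditions and tautomerise to the aryl enol ether faster than hydride arrives.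
     - The acetate may be cleaved before desilylation, which leaves a carbinol that does not eliminate.
     - Borane may add to the allyl group.
   - Fallback (cationic instead of quinone methide deoxygenation), setting out from 7:
     - Ionic hydrogenation with Et3SiH (5 equiv) and CF3CO2H in CH2Cl2 at −20 to 0 °C ionises the ring B-stabilised benzylic carbinol and delivers hydride to C7. The terminal alkene is not reduced under these conditions.
     - The product is [4-[(2S)-2-(4-allyl-2,6-dimethoxyphenoxy)propyl]-2-methoxyphenoxy]triisopropylsilane F9.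
     - Bu4NF in THF at 0 °C then returns the route to 11.
     - A hydride shift from C8 would erode the configuration. It is disfavoured because the ring B-stabilised cation is the lower in energy, and the large excess of silane shortens its lifetime.

3. Step 3.
   - What may go wrong:
     - The silyl group may transfer from the electron-poor ring B oxygen to the more basic ring A phenoxide.
     - Dehydrobromination may give the aryl vinyl ketone, followed by conjugate addition with the wrong regiochemistry.
     - Substitution by the hindered phenoxide may be sluggish.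
   - Fallback (ether first, C7–aryl bond last, so the silyl ether never meets phenoxide or carbonate), setting out from 4:
     - Alkylation of 4 with racemic ethyl 2-bromopropanoate (K2CO3, acetone, reflux) gives ethyl 2-(4-allyl-2,6-dimethoxyphenoxy)propanoate F10.
     - MeNH(OMe)·HCl and i-PrMgCl give 2-(4-allyl-2,6-dimethoxyphenoxy)-N-methoxy-N-methylpropanamide F11.
     - Addition of [3-methoxy-4-(triisopropylsilyloxy)phenyl]lithium F4, made from (4-bromo-2-methoxyphenoxy)triisopropylsilane F3 as described for step 4, at −78 °C returns the route to 5.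

**Further compounds**
F1 | step 4 | ethyl (2S)-2-(4-allyl-2,6-dimethoxyphenoxy)propanoate | C=CCc1cc(OC)c(O[C@@H](C)C(=O)OCC)c(OC)c1
F2 | step 4 | (2S)-2-(4-allyl-2,6-dimethoxyphenoxy)-N-methoxy-N-methylpropanamide | C=CCc1cc(OC)c(O[C@@H](C)C(=O)N(C)OC)c(OC)c1
F3 | step 4 | (4-bromo-2-methoxyphenoxy)triisopropylsilane | COc1cc(Br)ccc1O[Si](C(C)C)(C(C)C)C(C)C
F4 | step 4 | [3-methoxy-4-(triisopropylsilyloxy)phenyl]lithium | [Li]c1ccc(O[Si](C(C)C)(C(C)C)C(C)C)c(OC)c1
F5 | step 4 | (2S)-2-(4-allyl-2,6-dimethoxyphenoxy)-1-[3-methoxy-4-(triisopropylsilyloxy)phenyl]propan-1-one | C=CCc1cc(OC)c(O[C@@H](C)C(=O)c2ccc(O[Si](C(C)C)(C(C)C)C(C)C)c(OC)c2)c(OC)c1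
F6 | step 4 | (1R,2S)-2-(4-allyl-2,6-dimethoxyphenoxy)-1-[3-methoxy-4-(triisopropylsilyloxy)phenyl]propan-1-ol | C=CCc1cc(OC)c(O[C@@H](C)[C@H](O)c2ccc(O[Si](C(C)C)(C(C)C)C(C)C)c(OC)c2)c(OC)c1
F7 | step 4 | (1R,2S)-2-(4-allyl-2,6-dimethoxyphenoxy)-1-[3-methoxy-4-(triisopropylsilyloxy)phenyl]propyl acetate | C=CCc1cc(OC)c(O[C@@H](C)[C@H](OC(C)=O)c2ccc(O[Si](C(C)C)(C(C)C)C(C)C)c(OC)c2)c(OC)c1
F8 | step 4 | 4-[(1R,2S)-1-acetoxy-2-(4-allyl-2,6-dimethoxyphenoxy)propyl]-2-methoxyphenoxide (anion shown) | C=CCc1cc(OC)c(O[C@@H](C)[C@H](OC(C)=O)c2ccc([O-])c(OC)c2)c(OC)c1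
F9 | step 6 | [4-[(2S)-2-(4-allyl-2,6-dimethoxyphenoxy)propyl]-2-methoxyphenoxy]triisopropylsilane | C=CCc1cc(OC)c(O[C@@H](C)Cc2ccc(O[Si](C(C)C)(C(C)C)C(C)C)c(OC)c2)c(OC)c1
F10 | step 3 | ethyl 2-(4-allyl-2,6-dimethoxyphenoxy)propanoate (racemic) | C=CCc1cc(OC)c(OC(C)C(=O)OCC)c(OC)c1
F11 | step 3 | 2-(4-allyl-2,6-dimethoxyphenoxy)-N-methoxy-N-methylpropanamide (racemic) | C=CCc1cc(OC)c(OC(C)C(=O)N(C)OC)c(OC)c1
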